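**Retrosynthetic overview**
- The (E)-propenyl group is installed last from an aryl aldehyde by Julia–Kocienski ethylidenation, because a propenyl group para to the ring oxygen would not survive the acid-catalysed key step.
- Key disconnection O1–C2 (a C–O bond): the trans-dihydrobenzofuran aldehyde is opened to an achiral 2-hydroxy-α-methylstilbene; a chiral Brønsted-acid hydroalkoxylation closes the dihydrofuran ring and sets C2 and C3 together.
- The stilbene C3–C3a bond comes from a Heck coupling of 5-iodovanillin with an (E)-propenylphenol, itself made from 3-hydroxy-4,5-dimethoxybenzaldehyde.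
- Ring order: both benzene rings are bought; the dihydrofuran ring is the only ring formed (step 3).

Assumption: both aldehydes and the ethyl PT-sulfone are bought; the sense of induction of the IDPi catalyst (BINOL core, 3,3'-Ar = 3,5-(CF3)2C6H3, N-Tf) cannot be predicted, so the enantiomer giving (2S,3S) is fixed in a first screen.

**Step 1**
Reactants: 1 3-hydroxy-4,5-dimethoxybenzaldehyde
Product: 2 2,3-dimethoxy-5-[(E)-prop-1-en-1-yl]phenol
Conditions: EtSO2PT (1.3 equiv), KHMDS (2.4 equiv), DME, −60 °C → rt; aq NH4Cl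
Reagents that add atoms: 5-(ethylsulfonyl)-1-phenyl-1H-tetrazole, CCS(=O)(=O)c1nnnn1-c1ccccc1
Why: Julia–Kocienski olefination: the metallated PT-sulfone adds to the aldehyde (phenol carried as its potassium salt), and Smiles rearrangement with loss of SO2 and tetrazolone gives the (E)-propenyl arene; no stereocentre is formed.

**Step 2**
Reactants: 2 2,3-dimethoxy-5-[(E)-prop-1-en-1-yl]phenol; 3 5-iodovanillin (4-hydroxy-3-iodo-5-methoxybenzaldehyde)
Product: 4 4-hydroxy-3-[(E)-1-(3-hydroxy-4,5-dimethoxyphenyl)prop-1-en-2-yl]-5-methoxybenzaldehyde (the two aryl groups trans across the C=C)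
Conditions: Pd(OAc)2 (5 mol %), n-Bu4NCl (1 equiv), NaHCO3 (3 equiv), DMF, 90 °C
Reagents that add atoms: none
Why: Mizoroki–Heck reaction under silver-free, halide-rich (Jeffery) conditions: aryl–Pd adds to the methyl-bearing alkene carbon so that Pd sits at the benzylic carbon, and syn β-H elimination gives the (E)-1,2-diarylpropene, the neutral conditions disfavouring phenoxide attack on benzyl–Pd (oxyarylation); no stereocentre is formed.

**Step 3**
Reactants: 4 4-hydroxy-3-[(E)-1-(3-hydroxy-4,5-dimethoxyphenyl)prop-1-en-2-yl]-5-methoxybenzaldehyde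
Product: 5 (2S,3S)-2-(3-hydroxy-4,5-dimethoxyphenyl)-7-methoxy-3-methyl-2,3-dihydro-1-benzofuran-5-carbaldehyde (2,3-trans)
Conditions: IDPi (5 mol %, whichever enantiomer delivers 2S,3S), 5 Å MS, CHCl3 (0.05 M), 0 °C → rt, stopped at full conversion
Reagents that add atoms: none
Why: Proposed new method: catalytic asymmetric 5-endo hydroalkoxylation of a 2-hydroxy-α-methylstilbene, in which the confined strong acid protonates C3 to give a contact ion pair of the C2 benzylic cation (stabilised by the 4-methoxy group of the 3-hydroxy-4,5-dimethoxyphenyl ring) with the chiral IDPi anion, reversible proton loss and re-addition interconverts the two C3-epimeric cations through the alkene (dynamic kinetic resolution), and the ortho-phenol forms the O1–C2 bond inside the chiral pocket anti to the C3 methyl, so the catalyst selects C3 (S) and C2 (S) follows as the trans isomer; the closest known reactions are IDPi-catalysed asymmetric intramolecular hydroalkoxylation of alkenols and the racemic, trans-selective acid-mediated closure of 1-aryl-2-(2-hydroxyaryl)propyl cations to dihydrobenzofuran neolignans.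

**Step 4**
Reactants: 5 (2S,3S)-2-(3-hydroxy-4,5-dimethoxyphenyl)-7-methoxy-3-methyl-2,3-dihydro-1-benzofuran-5-carbaldehyde
Product: 6 5-[(2S,3S)-7-methoxy-3-methyl-5-[(E)-prop-1-en-1-yl]-2,3-dihydro-1-benzofuran-2-yl]-2,3-dimethoxyphenol (CNP0299956.1)
Conditions: EtSO2PT (1.5 equiv), KHMDS (2.6 equiv), DME, −60 °C → rt; aq NH4Cl
Reagents that add atoms: 5-(ethylsulfonyl)-1-phenyl-1H-tetrazole, CCS(=O)(=O)c1nnnn1-c1ccccc1
Why: Julia–Kocienski olefination of the aryl aldehyde is expected to give mainly the (E)-propenyl group with KHMDS in DME; the ring-B phenol is carried as its potassium salt and neither C2–H nor C3–H is acidic enough to epimerise, so (2S,3S) is kept.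

**Compound list**
1 | 3-hydroxy-4,5-dimethoxybenzaldehyde | O=Cc1cc(O)c(OC)c(OC)c1 | starting material
2 | 2,3-dimethoxy-5-[(E)-prop-1-en-1-yl]phenol | C/C=C/c1cc(O)c(OC)c(OC)c1 | intermediate
3 | 5-iodovanillin (4-hydroxy-3-iodo-5-methoxybenzaldehyde) | O=Cc1cc(I)c(O)c(OC)c1 | starting material
4 | 4-hydroxy-3-[(E)-1-(3-hydroxy-4,5-dimethoxyphenyl)prop-1-en-2-yl]-5-methoxybenzaldehyde | O=Cc1cc(OC)c(O)c(c1)/C(C)=C/c1cc(O)c(OC)c(OC)c1 | intermediate
5 | (2S,3S)-2-(3-hydroxy-4,5-dimethoxyphenyl)-7-methoxy-3-methyl-2,3-dihydro-1-benzofuran-5-carbaldehyde | O=Cc1cc(OC)c2c(c1)[C@H](C)[C@@H](c1cc(O)c(OC)c(OC)c1)O2 | intermediate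
6 | 5-[(2S,3S)-7-methoxy-3-methyl-5-[(E)-prop-1-en-1-yl]-2,3-dihydro-1-benzofuran-2-yl]-2,3-dimethoxyphenol | C/C=C/c1cc(OC)c2c(c1)[C@H](C)[C@@H](c1cc(O)c(OC)c(OC)c1)O2 | target

**Total step count:** 4. **Longest linear sequence:** 4 (1 → 2 → 4 → 5 → 6).

**Steps most likely to fail and their fallbacks**

The step most likely to fail is step 3, the proposed new hydroalkoxylation. The risks are low ee if protonation is not reversible enough or the product re-ionises, competing protonation at C2, and catalyst binding to the aldehyde. The fallback uses known chemistry and sets out from 4. An achiral acid (TfOH, 5 mol %, CH2Cl2, 0 °C) effects the same cation cyclisation, which is established for o-hydroxystilbenes and is trans-selective. It gives the racemate, a 1:1 mixture of 5 and (2R,3R)-2-(3-hydroxy-4,5-dimethoxyphenyl)-7-methoxy-3-methyl-2,3-dihydro-1-benzofuran-5-carbaldehyde F2. Preparative SFC on an amylose-carbamate chiral phase then isolates 5, where the route is rejoined; this costs at most half the material.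

Second is step 2, the Heck coupling of an internal, electron-rich alkene with an ortho-phenoxide aryl iodide. It may be sluggish, give regioisomers, or leak into oxyarylation to racemic 5, which would have to be removed by chromatography. The fallback sets out from 1, so 2 is not needed. A boron–Wittig reaction with 1,1-bis(pinacolboryl)ethane (LiTMP, 2.2 equiv, THF, −78 °C → rt) gives 2,3-dimethoxy-5-[(Z)-2-(4,4,5,5-tetramethyl-1,3,2-dioxaborolan-2-yl)prop-1-en-1-yl]phenol F1, with aryl trans to boron (geometry to be confirmed by NOE). Suzuki–Miyaura coupling of F1 with 3 (Pd(dppf)Cl2, K3PO4, dioxane/H2O, 80 °C) proceeds with retention and comes back to the route at 4.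

Third is step 4, where the E/Z ratio of the Julia–Kocienski reaction on a substrate carrying a phenoxide is uncertain. The fallback sets out from 5. Wittig ethylidenation (EtPPh3Br and KOtBu, 2.5 equiv each, THF, 0 °C) gives a Z-rich alkene mixture whose main component is 5-[(2S,3S)-7-methoxy-3-methyl-5-[(Z)-prop-1-en-1-yl]-2,3-dihydro-1-benzofuran-2-yl]-2,3-dimethoxyphenol F3. Catalytic PdCl2(MeCN)2 (5 mol %, CH2Cl2, rt) then equilibrates F3 to the thermodynamically favoured E isomer, which is 6.

**Further compounds**
F1 | step 2 | 2,3-dimethoxy-5-[(Z)-2-(4,4,5,5-tetramethyl-1,3,2-dioxaborolan-2-yl)prop-1-en-1-yl]phenol | C/C(B1OC(C)(C)C(C)(C)O1)=C\c1cc(O)c(OC)c(OC)c1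
F2 | step 3 | (2R,3R)-2-(3-hydroxy-4,5-dimethoxyphenyl)-7-methoxy-3-methyl-2,3-dihydro-1-benzofuran-5-carbaldehyde | O=Cc1cc(OC)c2c(c1)[C@@H](C)[C@H](c1cc(O)c(OC)c(OC)c1)O2
F3 | step 4 | 5-[(2S,3S)-7-methoxy-3-methyl-5-[(Z)-prop-1-en-1-yl]-2,3-dihydro-1-benzofuran-2-yl]-2,3-dimethoxyphenol | C/C=C\c1cc(OC)c2c(c1)[C@H](C)[C@@H](c1cc(O)c(OC)c(OC)c1)O2
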